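Ring atoms are numbered as in the indene name of the target (C1, C2, C3, C3a, C4, C5, C6, C7, C7a); compound numbers are those of the steps below. The route is a proposal; nothing here has been run.

## The problem

1. Isospiculoic acid A (27) is a trans-fused hexahydroindan-2-one: a cyclohexene ring C3a–C4–C5–C6=C7–C7a fused through the C3a–C7a bond to a cyclopentanone C1–C2(=O)–C3.
2. It has six contiguous stereocentres (C1, C3, C3a, C4, C5, C7a). The hardest bond is C4–C5, which joins two all-carbon quaternary centres (C4: Et, CO2H; C5: Et, (E)-styryl) next to the trans ring fusion.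
3. The feature that opens the structure is that the ring alkene C6=C7 lies exactly between the C4–C5 and C3a–C7a bonds (the retron of a [4+2] cycloaddition), while C7a and C3a are joined a second time by the three atoms C1–C2–C3. Diene C7a=C7–C6=C5 and dienophile C3a=C4 are therefore parts of one chain.
4. In that chain C1 and C3 are allylic to trisubstituted alkenes whose cis substituent is an ethyl group (on C7 and on C4). Allylic 1,3-strain fixes their conformation, so these two centres can control C3a, C4, C5 and C7a, but they must themselves be set beforehand and independently (1,3-related across C2).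
5. C2 is not stereogenic in 27, so in a precursor it may be a carbinol of any configuration.
6. At the ketone level the open chain is fragile: C1 and C3 are α to the ketone and allylic, and C3 is the α-carbon of a vinylogous β-keto acid. Epimerisation and alkene migration threaten exactly the centres that carry the stereochemical information.
7. The chain needs three E-configured trisubstituted or conjugated alkenes, and the phenyl-conjugated triene is sensitive to acid and light.
8. The carboxyl on C4 sits between two quaternary carbons and cannot be freed by attack at its carbonyl, and the finished α,α′-disubstituted ketone and γ,δ-unsaturated acid tolerate neither strong base nor strong acid.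

## Retrosynthesis

**27 ⇒ 26 ⇒ 25 (functional-group changes).** The acid is released from allyl ester 26 by cleavage at the O–allyl bond, the only mild way into this hindered carboxyl. The ketone comes from the C2 carbinol of 25. Keeping C2 as a carbinol until the end means C1 and C3 are never enolisable while unsaturation is built next to them. The forward steps must be neutral.

**25 ⇒ 24 ⇒ 18 + 23 (key cut).** C4–C5 and C3a–C7a are cut together as a [4+2], and the enoate double bond of open-chain 24 is cut by a Wittig disconnection. Against its neighbours: C4–C5 can be made with control only if it closes a ring, and the only pericyclic retron that contains it is the one on C6=C7. Cuts at C5–C6, C6=C7, C7–C7a or at the ketone carbon leave the quaternary pair to an intermolecular or acyclic step. This is also the biogenetic pair of bonds, so no claim of a new disconnection is made; every other cut examined (below) was judged worse. What is chosen differently is the substrate and how it is reached: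
- hydroxy ester 24 rather than the keto acid, so C2 is a disposable centre;
- 24 is born in the flask from aldehyde 18 and ylide 23 and never isolated.

The precursor pair has three stereocentres (one disposable) and no ring; the product has seven stereocentres and both rings. The forward reaction must give the E-enoate, the endo (trans-fused) mode and one π-face.

**18 ⇒ 17 ⇒ 16.** Only the oxidation level and one silyl group change. The forward steps must oxidise the primary alcohol in the presence of the C2 carbinol and must not epimerise C3.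

**16 ⇒ 10 + 11 + 12.** The C6–C7 bond and the C5–styryl bond are cut, so the diene is assembled from three components around the four-carbon linchpin 11. C7=C7a comes from syn hydrozirconation of the alkyne of 10; the C5=C6 geometry is stored in the E-configured 11. This was preferred to olefination at C7=C7a or C5=C6, which gives E/Z mixtures for trisubstituted alkenes. The forward reaction needs regiocontrol in hydrozirconation and C–I before C–Br in coupling.

**10 ⇒ 5 + 8.** The C1–C2 bond is cut by a propargylation. C1 is set by centre-to-axis-to-centre chirality transfer from carbinol 4, and C3 is bought with 8. The C2 configuration set here is incidental. The alkyne is at once the latent C7=C7a alkene, carrying the C7 ethyl group.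

**Small pieces.** 5 ⇐ 4 ⇐ 3 ⇐ 1 + 2 (one catalytic asymmetric reduction); 8 ⇐ 7 ⇐ 6; 11 ⇐ 1; 23 ⇐ 22 ⇐ 21 ⇐ 19 + 20. All are one- or two-step operations on commercial materials.

## Roads not taken

**Alternative 1:** the most obvious route, the biogenetic one. The same two bonds are cut in the target itself, so the forward key step is thermal cyclisation of keto acid A1, built linearly by aldol and olefination chemistry. In A1, C4 (chain numbering) is α to the ketone and γ to the enoic acid, and C6 is α-keto and allylic to a triene. Both enolise easily and the C2=C3 alkene can move into conjugation with the ketone, so stereochemical information is at risk just before it is used. Avoiding this forces reduction and protection onto an already linear sequence. The chosen plan makes the same bonds from a carbinol-level chain, assembled convergently, with no protecting group on the tether and no isolated tetraene.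

**Alternative 2:** the same [4+2] between two molecules, diene ester A2 and enedioate A3, followed by Dieckmann closure of C2–C1 and decarboxylation. The diene has a Z-placed ethyl group on its terminus (s-cis form disfavoured) and the dienophile is trisubstituted. Without a tether there is no entropic help and no control of regiochemistry, endo/exo or π-face. The Dieckmann step would also scramble C1 and C3. More steps, less control.

**Alternative 3:** cut the cyclopentanone instead (C1–C2, C2–C3 and C3a–C7a) by an intramolecular Pauson–Khand reaction of enyne A4 to dienone A5, with the C4–C5 bond made earlier by an acyclic Ireland–Claisen rearrangement. The Claisen step needs defined geometry of a tetrasubstituted ester enolate to relate C4 to C5. A5 then needs a 1,4-reduction of a cross-ring dienone at a tetrasubstituted carbon to give the trans fusion, against 1,6-reduction and cis delivery. The chosen step sets the same centres in one event, stereospecifically.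

Key step: step 13

Remarks: 20 is used as the racemate (its stereocentre is lost in 23). In step 8 the hydroxyl of 10 is present as its metal alkoxide; 13 and 14 are written in the hydroxyl form.

## Route

Step 1
Reactants: 1 but-1-yne; 2 N-methoxy-N-methylpropanamide
Product: 3 hept-4-yn-3-one
Conditions: n-BuLi, THF, −78 °C; then 2, −78 → 0 °C; aq. NH4Cl
Reagents that add atoms: none
Why: Acylation of a lithium acetylide by a Weinreb amide; the N-methoxy chelate holds the tetrahedral adduct until work-up, so addition should stop at the ynone.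

Step 2
Reactants: 3 hept-4-yn-3-one
Product: 4 (S)-hept-4-yn-3-ol
Conditions: Ru[(S,S)-TsDPEN](p-cymene) (1 mol %), i-PrOH, rt
Reagents that add atoms: none
Why: Noyori asymmetric transfer hydrogenation of an ynone; the (S,S) catalyst distinguishes alkynyl from alkyl and should give the (S)-carbinol without reducing the triple bond. This is the only catalytic stereo-determining step.

Step 3
Reactants: 4 (S)-hept-4-yn-3-ol
Product: 5 (S)-hept-4-yn-3-yl methanesulfonate
Conditions: MsCl, Et3N, CH2Cl2, −78 → 0 °C
Reagents that add atoms: methanesulfonyl chloride, CS(=O)(=O)Cl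
Why: O-Sulfonylation with retention at carbon; the propargylic mesylate is used without chromatography.

Step 4
Reactants: 6 methyl (R)-3-hydroxy-2-methylpropanoate
Product: 7 methyl (R)-3-[(tert-butyldimethylsilyl)oxy]-2-methylpropanoate
Conditions: TBSCl, imidazole, DMF, rt
Reagents that add atoms: tert-butyldimethylsilyl chloride, CC(C)(C)[Si](C)(C)Cl
Why: Imidazole-promoted silylation of a primary alcohol; the purchased stereocentre (future C3) is untouched.

Step 5
Reactants: 7 methyl (R)-3-[(tert-butyldimethylsilyl)oxy]-2-methylpropanoate
Product: 8 (R)-3-[(tert-butyldimethylsilyl)oxy]-2-methylpropanal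
Conditions: DIBAL-H, CH2Cl2, −78 °C; Rochelle salt
Reagents that add atoms: none
Why: Half-reduction of an ester through the stable aluminium hemiacetal at −78 °C; non-basic, so the α-centre should not epimerise.

Step 6
Reactants: 5 (S)-hept-4-yn-3-yl methanesulfonate; 8 (R)-3-[(tert-butyldimethylsilyl)oxy]-2-methylpropanal
Product: 10 (2R,3R,4R)-1-[(tert-butyldimethylsilyl)oxy]-4-ethyl-2-methyloct-5-yn-3-ol, via allenylzinc 9 (not isolated)
Conditions: Pd(OAc)2 (5 mol %), PPh3 (5 mol %), Et2Zn, THF, −78 → −20 °C
Reagents that add atoms: none
Why: Marshall–Tamaru propargylation: Pd(0) opens the mesylate anti (SN2′), Et2Zn transmetalates with retention to 9, and 9 adds to 8 through a cyclic SE2′ transition state. Net inversion at the former carbinol carbon sets C4 (future C1) as R, the chair transition state gives the anti C3/C4 relation, and with (R)-8 this is the Felkin-matched pairing. C3 of 10 (future C2) is oxidised later, so its configuration is not critical.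

Step 7
Reactants: 1 but-1-yne
Product: 11 (E)-2-bromo-1-iodobut-1-ene
Conditions: IBr, CH2Cl2, −78 → 0 °C
Reagents that add atoms: iodine monobromide, BrI
Why: Electrophilic anti addition of I–Br to a terminal alkyne, iodine at the terminal carbon and bromide at the internal one; this should give the E-dihalide, whose two C–halogen bonds differ sharply in reactivity towards Pd(0).

Step 8
Reactants: 10 (2R,3R,4R)-1-[(tert-butyldimethylsilyl)oxy]-4-ethyl-2-methyloct-5-yn-3-ol; 11 (E)-2-bromo-1-iodobut-1-ene; 12 (E)-2-phenylethenylboronic acid
Product: 16 (2R,3R,4R,5E,7E,9E)-1-[(tert-butyldimethylsilyl)oxy]-4,6,8-triethyl-2-methyl-10-phenyldeca-5,7,9-trien-3-ol, via alkenylzirconocene chloride 13 (not isolated), via alkenylzinc chloride 14 (not isolated), via bromodiene 15 (not isolated)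
Conditions: Cp2Zr(H)Cl (2.5 equiv), THF, rt → 40 °C; ZnCl2; Pd(PPh3)4 (5 mol %), 11, rt; then 12, aq. K3PO4, 50 °C
Reagents that add atoms: none
Why: Hydrozirconation is syn and, after equilibration with excess reagent, should place Zr on the alkyne carbon next to CH2CH3 rather than next to the branched C4. Negishi coupling at the C–I bond of 11 and then Suzuki–Miyaura coupling at the C–Br bond both go with retention, so the 5E,7E geometry follows from the syn addition and from the anti addition of step 7.

Step 9
Reactants: 16 (2R,3R,4R,5E,7E,9E)-1-[(tert-butyldimethylsilyl)oxy]-4,6,8-triethyl-2-methyl-10-phenyldeca-5,7,9-trien-3-ol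
Product: 17 (2R,3R,4R,5E,7E,9E)-4,6,8-triethyl-2-methyl-10-phenyldeca-5,7,9-triene-1,3-diol
Conditions: TBAF, THF, 0 °C → rt
Reagents that add atoms: none
Why: Fluoride cleavage of a primary silyl ether; nothing in 16 is base-labile at this oxidation level.

Step 10
Reactants: 17 (2R,3R,4R,5E,7E,9E)-4,6,8-triethyl-2-methyl-10-phenyldeca-5,7,9-triene-1,3-diol
Product: 18 (2S,3R,4R,5E,7E,9E)-4,6,8-triethyl-3-hydroxy-2-methyl-10-phenyldeca-5,7,9-trienal
Conditions: TEMPO (10 mol %), PhI(OAc)2, CH2Cl2, rt
Reagents that add atoms: none
Why: Oxoammonium oxidation is much faster for a primary than for a hindered secondary alcohol, and the neutral medium should spare the α-centre of the β-hydroxy aldehyde, which is used at once (the descriptor at C2 changes by priority only).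

Step 11
Reactants: 19 prop-2-en-1-ol; 20 2-bromobutanoyl bromide
Product: 21 prop-2-en-1-yl 2-bromobutanoate
Conditions: pyridine, CH2Cl2, 0 °C
Reagents that add atoms: none
Why: Acylation of an alcohol by an acid bromide; the allyl ester is chosen so that the hindered carboxyl can later be freed at the O–alkyl bond.

Step 12
Reactants: 21 prop-2-en-1-yl 2-bromobutanoate
Product: 23 prop-2-en-1-yl 2-(triphenyl-λ5-phosphanylidene)butanoate, via phosphonium bromide 22 (not isolated)
Conditions: PPh3, toluene, 90 °C; then aq. NaOH, CH2Cl2, rt
Reagents that add atoms: triphenylphosphine, c1ccc(cc1)P(c1ccccc1)c1ccccc1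
Why: SN2 quaternisation of PPh3 by the α-bromo ester and deprotonation give a stabilised ylide that can be stored.

Step 13
Reactants: 18 (2S,3R,4R,5E,7E,9E)-4,6,8-triethyl-3-hydroxy-2-methyl-10-phenyldeca-5,7,9-trienal; 23 prop-2-en-1-yl 2-(triphenyl-λ5-phosphanylidene)butanoate
Product: 25 prop-2-en-1-yl (1R,2S,3R,3aS,4S,5R,7aS)-1,4,5,7-tetraethyl-2-hydroxy-3-methyl-5-[(E)-2-phenylethenyl]-2,3,3a,4,5,7a-hexahydro-1H-indene-4-carboxylate, via hydroxy tetraenoate 24 (not isolated)
Conditions: CH2Cl2, 40 °C; then toluene, BHT (cat.), 105 °C
Reagents that add atoms: none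
Why: The stabilised ylide 23 converts 18 into enoate 24 (Wittig reaction; E because oxaphosphetane formation is reversible for ester ylides), and on heating 24 undergoes a concerted suprafacial intramolecular Diels–Alder reaction between diene C7a=C7–C6=C5 and enoate C3a=C4 (ring numbering of 27). The closest known reaction type is the thermal type-1 intramolecular Diels–Alder reaction of ester-terminated (E)-1,3,8-nonatrienes with allylic stereocentres, which gives trans-fused hydrindenes. The cyclohexene closes by [4+2] formation of C4–C5 and C3a–C7a; the cyclopentane is closed by the same C3a–C7a bond across the tether C1–C2–C3, which also fixes the regiochemistry (the distal diene would need a seven-membered ring). C4 and C5 follow from alkene geometry by suprafacial addition: the E-enoate and the diene terminus with styryl outside and ethyl inside put the two ethyl groups cis and the ester cis to styryl. The trans relation of C3a–H and C7a–H follows from the endo transition state (ester under the diene) of an E-diene on a three-atom tether. The absolute sense is relayed from C1 and C3: each places its hydrogen in the plane of the adjacent alkene, eclipsing the cis ethyl group on C7 or C4 (allylic 1,3-strain), which puts the tether on one face of both π systems, and in the (1R,3R) series both preferences select the same endo transition state. The selectivities needed are E-olefination, endo over exo and one π-face; ylide stabilisation secures the first and the two matched allylic centres with the short tether secure the others, while the C2 carbinol has no controlling role.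

Step 14
Reactants: 25 prop-2-en-1-yl (1R,2S,3R,3aS,4S,5R,7aS)-1,4,5,7-tetraethyl-2-hydroxy-3-methyl-5-[(E)-2-phenylethenyl]-2,3,3a,4,5,7a-hexahydro-1H-indene-4-carboxylate
Product: 26 prop-2-en-1-yl (1R,3R,3aS,4S,5R,7aS)-1,4,5,7-tetraethyl-3-methyl-2-oxo-5-[(E)-2-phenylethenyl]-2,3,3a,4,5,7a-hexahydro-1H-indene-4-carboxylate
Conditions: Dess–Martin periodinane, NaHCO3, CH2Cl2, rt
Reagents that add atoms: none
Why: Dess–Martin oxidation of a secondary alcohol under buffered, non-basic conditions; C1 and C3 should not enolise and the alkenes are inert.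

Step 15
Reactants: 26 prop-2-en-1-yl (1R,3R,3aS,4S,5R,7aS)-1,4,5,7-tetraethyl-3-methyl-2-oxo-5-[(E)-2-phenylethenyl]-2,3,3a,4,5,7a-hexahydro-1H-indene-4-carboxylate
Product: 27 (1R,3R,3aS,4S,5R,7aS)-1,4,5,7-tetraethyl-3-methyl-2-oxo-5-[(E)-2-phenylethenyl]-2,3,3a,4,5,7a-hexahydro-1H-indene-4-carboxylic acid (isospiculoic acid A)
Conditions: Pd(PPh3)4 (5 mol %), morpholine, THF, rt
Reagents that add atoms: none
Why: Tsuji–Trost-type deallylation cleaves the ester at the O–allyl bond through a π-allyl complex, so the hindrance at C4 is irrelevant and neither acid nor base touches the α-keto centres or the γ,δ-unsaturated acid.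

## Compound list

1 | but-1-yne | CCC#C | starting material
2 | N-methoxy-N-methylpropanamide | CCC(=O)N(C)OC | starting material
3 | hept-4-yn-3-one | CCC#CC(=O)CC | intermediate
4 | (S)-hept-4-yn-3-ol | CCC#C[C@@H](O)CC | intermediate
5 | (S)-hept-4-yn-3-yl methanesulfonate | CCC#C[C@@H](OS(C)(=O)=O)CC | intermediate
6 | methyl (R)-3-hydroxy-2-methylpropanoate | COC(=O)[C@H](C)CO | starting material
7 | methyl (R)-3-[(tert-butyldimethylsilyl)oxy]-2-methylpropanoate | COC(=O)[C@H](C)CO[Si](C)(C)C(C)(C)C | intermediate
8 | (R)-3-[(tert-butyldimethylsilyl)oxy]-2-methylpropanal | O=C[C@H](C)CO[Si](C)(C)C(C)(C)C | intermediate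
9 | (aR)-ethyl(hepta-3,4-dien-3-yl)zinc | CC[Zn]C(CC)=[C@]=C([H])CC | intermediate (not isolated)
10 | (2R,3R,4R)-1-[(tert-butyldimethylsilyl)oxy]-4-ethyl-2-methyloct-5-yn-3-ol | CCC#C[C@@H](CC)[C@@H](O)[C@H](C)CO[Si](C)(C)C(C)(C)C | intermediate
11 | (E)-2-bromo-1-iodobut-1-ene | I/C=C(/Br)CC | intermediate
12 | (E)-2-phenylethenylboronic acid | OB(O)/C=C/c1ccccc1 | starting material
13 | chlorobis(cyclopentadienyl)[(3E,5R,6R,7R)-8-[(tert-butyldimethylsilyl)oxy]-5-ethyl-6-hydroxy-7-methyloct-3-en-3-yl]zirconium | CC/C(=C\[C@@H](CC)[C@@H](O)[C@H](C)CO[Si](C)(C)C(C)(C)C)[Zr](Cl)(C1C=CC=C1)C1C=CC=C1 | intermediate (not isolated)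
14 | chloro[(3E,5R,6R,7R)-8-[(tert-butyldimethylsilyl)oxy]-5-ethyl-6-hydroxy-7-methyloct-3-en-3-yl]zinc | CC/C(=C\[C@@H](CC)[C@@H](O)[C@H](C)CO[Si](C)(C)C(C)(C)C)[Zn]Cl | intermediate (not isolated)
15 | (2R,3R,4R,5E,7E)-8-bromo-1-[(tert-butyldimethylsilyl)oxy]-4,6-diethyl-2-methyldeca-5,7-dien-3-ol | Br/C(CC)=C/C(CC)=C/[C@@H](CC)[C@@H](O)[C@H](C)CO[Si](C)(C)C(C)(C)C | intermediate (not isolated)
16 | (2R,3R,4R,5E,7E,9E)-1-[(tert-butyldimethylsilyl)oxy]-4,6,8-triethyl-2-methyl-10-phenyldeca-5,7,9-trien-3-ol | c1ccccc1/C=C/C(CC)=C/C(CC)=C/[C@@H](CC)[C@@H](O)[C@H](C)CO[Si](C)(C)C(C)(C)C | intermediate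
17 | (2R,3R,4R,5E,7E,9E)-4,6,8-triethyl-2-methyl-10-phenyldeca-5,7,9-triene-1,3-diol | c1ccccc1/C=C/C(CC)=C/C(CC)=C/[C@@H](CC)[C@@H](O)[C@H](C)CO | intermediate
18 | (2S,3R,4R,5E,7E,9E)-4,6,8-triethyl-3-hydroxy-2-methyl-10-phenyldeca-5,7,9-trienal | c1ccccc1/C=C/C(CC)=C/C(CC)=C/[C@@H](CC)[C@@H](O)[C@H](C)C=O | intermediate
19 | prop-2-en-1-ol | C=CCO | starting material
20 | 2-bromobutanoyl bromide (racemic) | CCC(Br)C(Br)=O | starting material
21 | prop-2-en-1-yl 2-bromobutanoate (racemic) | CCC(Br)C(=O)OCC=C | intermediate
22 | [1-oxo-1-(prop-2-en-1-yloxy)butan-2-yl]triphenylphosphonium bromide | CCC(C(=O)OCC=C)[P+](c1ccccc1)(c1ccccc1)c1ccccc1.[Br-] | intermediate (not isolated)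
23 | prop-2-en-1-yl 2-(triphenyl-λ5-phosphanylidene)butanoate | CCC(C(=O)OCC=C)=P(c1ccccc1)(c1ccccc1)c1ccccc1 | intermediate
24 | prop-2-en-1-yl (2E,4R,5S,6R,7E,9E,11E)-2,6,8,10-tetraethyl-5-hydroxy-4-methyl-12-phenyldodeca-2,7,9,11-tetraenoate | c1ccccc1/C=C/C(CC)=C/C(CC)=C/[C@@H](CC)[C@@H](O)[C@H](C)/C=C(\CC)C(=O)OCC=C | intermediate (not isolated)
25 | prop-2-en-1-yl (1R,2S,3R,3aS,4S,5R,7aS)-1,4,5,7-tetraethyl-2-hydroxy-3-methyl-5-[(E)-2-phenylethenyl]-2,3,3a,4,5,7a-hexahydro-1H-indene-4-carboxylate | CCC1=C[C@](/C=C/c2ccccc2)(CC)[C@@](CC)(C(=O)OCC=C)[C@H]2[C@H]1[C@@H](CC)[C@@H](O)[C@@H]2C | intermediate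
26 | prop-2-en-1-yl (1R,3R,3aS,4S,5R,7aS)-1,4,5,7-tetraethyl-3-methyl-2-oxo-5-[(E)-2-phenylethenyl]-2,3,3a,4,5,7a-hexahydro-1H-indene-4-carboxylate | CCC1=C[C@](/C=C/c2ccccc2)(CC)[C@@](CC)(C(=O)OCC=C)[C@H]2[C@H]1[C@@H](CC)C(=O)[C@@H]2C | intermediate
27 | (1R,3R,3aS,4S,5R,7aS)-1,4,5,7-tetraethyl-3-methyl-2-oxo-5-[(E)-2-phenylethenyl]-2,3,3a,4,5,7a-hexahydro-1H-indene-4-carboxylic acid (isospiculoic acid A) | CCC1=C[C@](/C=C/c2ccccc2)(CC)[C@@](CC)(C(=O)O)[C@H]2[C@H]1[C@@H](CC)C(=O)[C@@H]2C | target

## Step count and least certain steps

Total step count: 15. Longest linear sequence: 10 steps (1, 2, 3, 6, 8, 9, 10, 13, 14, 15).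

**Step 13 (key step).** Three processes could fail:
- incomplete endo/exo and π-facial discrimination in a purely thermal cycloaddition of an unprotected carbinol;
- slow cyclisation caused by the inside ethyl group on the diene terminus, so that a [1,5]-hydrogen shift in the Z-substituted diene competes;
- epimerisation of the α-centre of the β-hydroxy aldehyde 18 (or retro-aldol loss) during the warm olefination.

The fallback replaces the thermal cascade by a Lewis-acid-promoted cycloaddition of an isolated, silyl-protected tetraene. It sets out from 16 and comes back to the route at 25. Silylation (TBSOTf, 2,6-lutidine) gives the bis-silyl ether F1. Selective removal of the primary silyl group (HF·pyridine, THF/pyridine) gives the alcohol F2. Dess–Martin oxidation gives the β-silyloxy aldehyde F3, which has no free β-hydroxyl and is more robust at its α-centre. Wittig reaction with 23 at room temperature gives the silyloxy tetraenoate F4, which is isolated. Me2AlCl in CH2Cl2 at −40 to 0 °C (ester complexation lowers the dienophile LUMO and tightens the endo transition state) gives the silyl ether cycloadduct F5, and HF·pyridine returns 25.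

**Step 8.** Two processes could fail: loss of regiocontrol in the hydrozirconation (zirconium delivered to the carbon next to C4, possibly directed by the alkoxide), and stalling or loss of C–I/C–Br chemoselectivity when the second coupling is run in the presence of zirconium and zinc salts. The fallback changes the regiochemistry-determining principle and separates the couplings. It sets out from 10 and comes back at 15, then 16. Hydroboration with dicyclohexylborane (kinetic, sterically governed syn addition) gives the alkenylborane F6. Suzuki–Miyaura coupling of F6 with 11 at the C–I bond (Pd(PPh3)4, aq. NaOH) gives 15, which is isolated and purified. A separate Suzuki–Miyaura coupling of 15 with 12 gives 16.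

**Step 6.** Partial racemisation of allenylzinc 9 before it is trapped would erode the configuration of the future C1, and the anti selectivity of the addition could be incomplete. The fallback uses an isolable, configurationally stable allenylboron reagent instead of the transient allenylzinc. It sets out from 4 and comes back at 10. Methyl chloroformate and pyridine give the carbonate F7. Copper-catalysed anti-SN2′ borylation with bis(pinacolato)diboron gives the allenylboronate F8, which can be purified. Uncatalysed addition of F8 to 8 through a closed six-membered transition state gives 10 with the same sense of chirality transfer.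

## Further compounds

F1 | step 13 | (2R,3R,4R,5E,7E,9E)-1,3-bis[(tert-butyldimethylsilyl)oxy]-4,6,8-triethyl-2-methyl-10-phenyldeca-5,7,9-triene | c1ccccc1/C=C/C(CC)=C/C(CC)=C/[C@@H](CC)[C@@H](O[Si](C)(C)C(C)(C)C)[C@H](C)CO[Si](C)(C)C(C)(C)C
F2 | step 13 | (2R,3R,4R,5E,7E,9E)-3-[(tert-butyldimethylsilyl)oxy]-4,6,8-triethyl-2-methyl-10-phenyldeca-5,7,9-trien-1-ol | c1ccccc1/C=C/C(CC)=C/C(CC)=C/[C@@H](CC)[C@@H](O[Si](C)(C)C(C)(C)C)[C@H](C)CO
F3 | step 13 | (2S,3R,4R,5E,7E,9E)-3-[(tert-butyldimethylsilyl)oxy]-4,6,8-triethyl-2-methyl-10-phenyldeca-5,7,9-trienal | c1ccccc1/C=C/C(CC)=C/C(CC)=C/[C@@H](CC)[C@@H](O[Si](C)(C)C(C)(C)C)[C@H](C)C=O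
F4 | step 13 | prop-2-en-1-yl (2E,4R,5S,6R,7E,9E,11E)-5-[(tert-butyldimethylsilyl)oxy]-2,6,8,10-tetraethyl-4-methyl-12-phenyldodeca-2,7,9,11-tetraenoate | c1ccccc1/C=C/C(CC)=C/C(CC)=C/[C@@H](CC)[C@@H](O[Si](C)(C)C(C)(C)C)[C@H](C)/C=C(\CC)C(=O)OCC=C
F5 | step 13 | prop-2-en-1-yl (1R,2S,3R,3aS,4S,5R,7aS)-2-[(tert-butyldimethylsilyl)oxy]-1,4,5,7-tetraethyl-3-methyl-5-[(E)-2-phenylethenyl]-2,3,3a,4,5,7a-hexahydro-1H-indene-4-carboxylate | CCC1=C[C@](/C=C/c2ccccc2)(CC)[C@@](CC)(C(=O)OCC=C)[C@H]2[C@H]1[C@@H](CC)[C@@H](O[Si](C)(C)C(C)(C)C)[C@@H]2C
F6 | step 8 | dicyclohexyl[(3Z,5R,6R,7R)-8-[(tert-butyldimethylsilyl)oxy]-5-ethyl-6-hydroxy-7-methyloct-3-en-3-yl]borane | CC/C(=C\[C@@H](CC)[C@@H](O)[C@H](C)CO[Si](C)(C)C(C)(C)C)B(C1CCCCC1)C1CCCCC1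
F7 | step 6 | (S)-hept-4-yn-3-yl methyl carbonate | CCC#C[C@@H](OC(=O)OC)CC
F8 | step 6 | (aS)-2-(hepta-3,4-dien-3-yl)-4,4,5,5-tetramethyl-1,3,2-dioxaborolane | CCC(B1OC(C)(C)C(C)(C)O1)=[C@@]=C([H])CC
A1 | alternative 1 | (2E,4R,6R,7E,9E,11E)-2,6,8,10-tetraethyl-4-methyl-5-oxo-12-phenyldodeca-2,7,9,11-tetraenoic acid | OC(=O)/C(CC)=C/[C@@H](C)C(=O)[C@H](CC)/C=C(CC)/C=C(CC)/C=C/c1ccccc1
A2 | alternative 2 | methyl (2R,3E,5E,7E)-2,4,6-triethyl-8-phenylocta-3,5,7-trienoate | COC(=O)[C@H](CC)/C=C(CC)/C=C(CC)/C=C/c1ccccc1
A3 | alternative 2 | dimethyl (2E,4R)-2-ethyl-4-methylpent-2-enedioate | COC(=O)/C(CC)=C/[C@@H](C)C(=O)OC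
A4 | alternative 3 | methyl (2S,3R,4Z)-2,3,5-triethyl-3-[(E)-2-phenylethenyl]-2-[(1E)-prop-1-en-1-yl]non-4-en-6-ynoate | CCC#C/C(CC)=C\[C@](/C=C/c1ccccc1)(CC)[C@@](CC)(C(=O)OC)/C=C/C
A5 | alternative 3 | methyl (3R,3aR,4S,5R)-1,4,5,7-tetraethyl-3-methyl-2-oxo-5-[(E)-2-phenylethenyl]-3,3a,4,5-tetrahydro-2H-indene-4-carboxylate | CCC1=C[C@](/C=C/c2ccccc2)(CC)[C@@](CC)(C(=O)OC)[C@H]2C1=C(CC)C(=O)[C@@H]2C
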